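**Retrosynthetic overview**

1. Target ⇒ remove three O-methyl groups last; disconnect the C8–acyl bond (Friedel–Crafts) to (R)-5,7-dimethoxy-4-phenylchroman-2-one and 3-(4-methoxyphenyl)propanoyl chloride.
2. The strategy rests on the lactone ring O1–C2–C3–C4–C4a–C8a: C2 is a single carbonyl carbon between the C3 methylene and O1, and the only stereocentre, C4 (bearing phenyl and ring A), is an alkene carbon plus one hydrogen.
3. C2–C3 and C2–O1 are therefore cut together: CO is placed between the CH2 terminus of 3,5-dimethoxy-2-(1-phenylethenyl)phenol and its phenol oxygen by an asymmetric palladium hydride cyclocarbonylation that also sets C4.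
4. The alkene phenol comes from 2-hydroxy-4,6-dimethoxybenzophenone (MeMgBr, dehydration), made from symmetric 1,3,5-trimethoxybenzene and benzoyl chloride, so no regiochemical question arises before the key step.
5. Ring order: ring A and both phenyl rings are bought; the lactone ring is the only ring formed (step 4); the C8 side chain is attached afterwards.

Key step: step 4

Assumption: the sense of induction of the chiral diphosphine in step 4 cannot be predicted, so the DIOP antipode written is provisional and the one that gives the 4R lactone is used; the side-chain phenol is carried as its methyl ether so that one BBr3 treatment ends the route.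

**Route**

Step 1
Reactants: 1 1,3,5-trimethoxybenzene; 2 benzoyl chloride
Product: 3 (2,4,6-trimethoxyphenyl)(phenyl)methanone (2,4,6-trimethoxybenzophenone)
Conditions: AlCl3 (1.1 equiv), CH2Cl2, 0 °C to rt
Reagents that add atoms: none
Why: Friedel–Crafts acylation of the threefold-symmetric, strongly activated arene can give only one monoketone, and the acyl group then deactivates the ring towards a second acylation.

Step 2
Reactants: 3 (2,4,6-trimethoxyphenyl)(phenyl)methanone
Product: 4 (2-hydroxy-4,6-dimethoxyphenyl)(phenyl)methanone
Conditions: BCl3 (1.2 equiv), CH2Cl2, −78 to 0 °C; aq. work-up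
Reagents that add atoms: none
Why: Chelation-controlled Lewis acid ether cleavage, in which BCl3 bound to the ketone oxygen removes one of the two equivalent ortho methyl groups through a six-membered boron chelate and leaves the para methoxy group and the second ortho methoxy group intact.

Step 3
Reactants: 4 (2-hydroxy-4,6-dimethoxyphenyl)(phenyl)methanone
Product: 6 3,5-dimethoxy-2-(1-phenylethenyl)phenol, via tertiary carbinol 5 (not isolated)
Conditions: MeMgBr (3 equiv), THF, 0 °C to rt; 1 M HCl work-up; then TsOH·H2O (5 mol %), toluene, rt
Reagents that add atoms: methylmagnesium bromide, C[Mg]Br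
Why: Grignard addition to the non-enolisable ketone (one equivalent is spent on the phenol) gives a tertiary, doubly benzylic carbinol whose acid-catalysed E1 dehydration can only take a hydrogen from the new methyl group, so the 1,1-diarylethene is the sole alkene.

Step 4
Reactants: 6 3,5-dimethoxy-2-(1-phenylethenyl)phenol; 7 carbon monoxide
Product: 8 (4R)-5,7-dimethoxy-4-phenylchroman-2-one
Conditions: Pd(OAc)2 (5 mol %), (R,R)-DIOP (6 mol %, antipode as required for 4R), CO (30 bar), H2 (5 bar), toluene, 90 °C
Reagents that add atoms: none
Why: Proposed new method: the cationic hydride [(DIOP)PdH]+ (divalent palladium), formed from Pd(OAc)2, the diphosphine and H2, should add to the alkene with hydrogen to the diaryl carbon (C4) and palladium to the CH2 carbon (C3), CO should insert into the primary alkyl–palladium bond (C2–C3), and the ortho phenol should attack the acylpalladium (C2–O1) to release 8 and regenerate the hydride. The closest known reaction types are the non-asymmetric palladium hydride cyclocarbonylation of 2-vinyl- and 2-isopropenylphenols to dihydrocoumarins under CO/H2 with Pd(OAc)2 and 1,4-bis(diphenylphosphino)butane, of which DIOP is the chiral analogue, and the asymmetric anti-Markovnikov hydroalkoxycarbonylation of α-methylstyrene with PdCl2/DIOP; an enantioselective ring-closing version on a 1,1-diarylethene is not known. The lactone ring closes by a 6-exo-trig acyl substitution of the phenol oxygen at the acyl carbon. C4 is set in the hydropalladation, where the chiral diphosphine has to deliver hydride to the Si face of the diaryl carbon for the R configuration; it can distinguish the conjugated, coplanar phenyl group from ring A, which its two ortho oxygen substituents turn out of the alkene plane. The step needs anti-Markovnikov regioselectivity (the alternative is a benzofuranone with a quaternary carbon), which the two aryl groups secure by making the tertiary alkylpalladium too crowded, and chemoselectivity over hydrogenation and acid-induced dimerisation of the alkene, which the low H2 pressure and the absence of strong acid should secure.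

Step 5
Reactants: 9 3-(4-methoxyphenyl)propanoic acid
Product: 10 3-(4-methoxyphenyl)propanoyl chloride
Conditions: (COCl)2 (1.3 equiv), DMF (cat.), CH2Cl2, 0 °C to rt; evaporate, use crude
Reagents that add atoms: oxalyl chloride, O=C(Cl)C(=O)Cl
Why: Standard acid chloride formation with oxalyl chloride under DMF catalysis (Vilsmeier-type chloroiminium activation), which leaves the aryl methyl ether untouched and gives only volatile by-products.

Step 6
Reactants: 8 (4R)-5,7-dimethoxy-4-phenylchroman-2-one; 10 3-(4-methoxyphenyl)propanoyl chloride
Product: 11 (4R)-5,7-dimethoxy-8-[3-(4-methoxyphenyl)propanoyl]-4-phenylchroman-2-one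
Conditions: AlCl3 (2.5 equiv, added in portions), CH2Cl2, −10 to 0 °C; ice/dil. HCl quench
Reagents that add atoms: none
Why: Friedel–Crafts acylation of ring A, expected at C8 because C8 is para to the C5 and ortho to the C7 methoxy group (the site at which 5,7-dialkoxycoumarins and 5,7-dialkoxyflavones are substituted), while C6 is screened by the C5 methoxy group whose methyl is turned towards it by the peri substituents at C4, and the C4 stereocentre has no pathway for epimerisation at 0 °C.

Step 7
Reactants: 11 (4R)-5,7-dimethoxy-8-[3-(4-methoxyphenyl)propanoyl]-4-phenylchroman-2-one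
Product: 12 (4R)-5,7-dihydroxy-8-[3-(4-hydroxyphenyl)propanoyl]-4-phenylchroman-2-one
Conditions: BBr3 (8 equiv), CH2Cl2, −78 °C to rt; ice-water quench, no base
Reagents that add atoms: none
Why: Ether cleavage with BBr3 (bromide attacks the methyl of each boron-complexed ether) frees the three phenols, the aryl lactone and C4 are inert under anhydrous conditions, and the cold, base-free work-up avoids opening of the lactone, which could reclose on the C5 oxygen to the 6-acyl isomer.

**Compound list**

1 | 1,3,5-trimethoxybenzene | COc1cc(OC)cc(OC)c1 | starting material
2 | benzoyl chloride | O=C(Cl)c1ccccc1 | starting material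
3 | (2,4,6-trimethoxyphenyl)(phenyl)methanone | COc1cc(OC)c(C(=O)c2ccccc2)c(OC)c1 | intermediate
4 | (2-hydroxy-4,6-dimethoxyphenyl)(phenyl)methanone | COc1cc(O)c(C(=O)c2ccccc2)c(OC)c1 | intermediate
5 | 2-(1-hydroxy-1-phenylethyl)-3,5-dimethoxyphenol (racemic tertiary carbinol, not isolated) | CC(O)(c1ccccc1)c1c(O)cc(OC)cc1OC | intermediate
6 | 3,5-dimethoxy-2-(1-phenylethenyl)phenol | C=C(c1ccccc1)c1c(O)cc(OC)cc1OC | intermediate
7 | carbon monoxide | [C-]#[O+] | starting material
8 | (4R)-5,7-dimethoxy-4-phenylchroman-2-one | O=C1C[C@H](c2ccccc2)c2c(OC)cc(OC)cc2O1 | intermediate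
9 | 3-(4-methoxyphenyl)propanoic acid | COc1ccc(CCC(=O)O)cc1 | starting material
10 | 3-(4-methoxyphenyl)propanoyl chloride | COc1ccc(CCC(=O)Cl)cc1 | intermediate
11 | (4R)-5,7-dimethoxy-8-[3-(4-methoxyphenyl)propanoyl]-4-phenylchroman-2-one | O=C1C[C@H](c2ccccc2)c2c(OC)cc(OC)c(C(=O)CCc3ccc(OC)cc3)c2O1 | intermediate
12 | (4R)-5,7-dihydroxy-8-[3-(4-hydroxyphenyl)propanoyl]-4-phenylchroman-2-one | O=C1C[C@H](c2ccccc2)c2c(O)cc(O)c(C(=O)CCc3ccc(O)cc3)c2O1 | target

**Step count**

Total steps: 7. Longest linear sequence: 6 steps (1, 2, 3, 4, 6, 7); step 5 is a one-step branch.

**Steps most likely to fail**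

Step 4. The hydropalladation may be slow or poorly face-selective, insertion may go the Markovnikov way, the alkene may be hydrogenated, or the hindered phenol may fail to capture the acylpalladium. A change of diphosphine would be tried first. The fallback uses known chemistry, sets out from 4 and returns at 8. Wittig olefination of 4 with ethyl (triphenylphosphoranylidene)acetate in hot N,N-diethylaniline should give ethyl (Z)-3-(2-hydroxy-4,6-dimethoxyphenyl)-3-phenylprop-2-enoate F1, which lactonises in the flask to 5,7-dimethoxy-4-phenylcoumarin F2. Asymmetric conjugate reduction of this 4-arylcoumarin with CuH (from Cu(OAc)2, a DTBM-SEGPHOS antipode chosen to give 4R, diethoxymethylsilane and t-BuOH in toluene) is a known reaction type. It usually runs on to the lactol, so (4R)-5,7-dimethoxy-4-phenylchroman-2-ol F3 is expected, and oxidation with TEMPO (cat.)/PhI(OAc)2 should return lactone 8.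

Step 6. Acylation may go to C6 instead of C8, a second acyl group may enter, or 10 may be consumed by cyclisation to an indanone; partial loss of the C7 methyl group would be harmless because step 7 removes it. The site would be checked by NOE (a C6 hydrogen must see both methoxy groups). The fallback sets out from 8 and returns at 12 with the order of the last two operations reversed. BBr3 in CH2Cl2 should give (4R)-5,7-dihydroxy-4-phenylchroman-2-one F4; at this stage opening and reclosing of the lactone is harmless because the two ring A oxygens next to C4a are equivalent in the opened acid. F4 is then acylated with commercial 3-(4-hydroxyphenyl)propanoic acid (OC(=O)CCc1ccc(O)cc1) in BF3·OEt2 at the lowest temperature that gives conversion. The free C5 hydroxyl is now the strongest para director and should guide the acyl group to C8, as in the acylation of 5,7-dihydroxycoumarins, giving 12 directly.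

Step 3. Addition to the magnesium-chelated, doubly ortho-substituted ketone may stall, and the electron-rich diarylethene may dimerise under the acid used for dehydration. The fallback sets out from 4, returns at 6 and uses base only. Silylation of 4 (TBSCl, imidazole, DMF) should give [2-(tert-butyldimethylsilyloxy)-4,6-dimethoxyphenyl](phenyl)methanone F5, which is no longer chelated. Wittig methylenation (Ph3PCH3Br, KOtBu, THF, reflux) should give tert-butyl[3,5-dimethoxy-2-(1-phenylethenyl)phenoxy]dimethylsilane F6, and TBAF in THF should release 6.

**Further compounds**

F1 | step 4 | ethyl (Z)-3-(2-hydroxy-4,6-dimethoxyphenyl)-3-phenylprop-2-enoate | CCOC(=O)/C=C(/c1ccccc1)c1c(O)cc(OC)cc1OC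
F2 | step 4 | 5,7-dimethoxy-4-phenyl-2H-chromen-2-one | O=C1C=C(c2ccccc2)c2c(OC)cc(OC)cc2O1
F3 | step 4 | (4R)-5,7-dimethoxy-4-phenylchroman-2-ol (mixture at C2) | OC1C[C@H](c2ccccc2)c2c(OC)cc(OC)cc2O1
F4 | step 6 | (4R)-5,7-dihydroxy-4-phenylchroman-2-one | O=C1C[C@H](c2ccccc2)c2c(O)cc(O)cc2O1
F5 | step 3 | [2-(tert-butyldimethylsilyloxy)-4,6-dimethoxyphenyl](phenyl)methanone | COc1cc(OC)c(C(=O)c2ccccc2)c(O[Si](C)(C)C(C)(C)C)c1
F6 | step 3 | tert-butyl[3,5-dimethoxy-2-(1-phenylethenyl)phenoxy]dimethylsilane | C=C(c1ccccc1)c1c(O[Si](C)(C)C(C)(C)C)cc(OC)cc1OC
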